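Late in the two earlier runs the substrate is still falling, so you must decide whether a reading at 2.5 d can close this flask or whether it has to be left running.

| flask | substrate | coupling partner | remark | time |
|---|---|---|---|---|
| red | 46 mM | 22 mM | run made earlier |  |
| violet | 46 mM | 33 mM | run made earlier |  |
| flask | 46 mM | 43.7 mM |  | 2.5 d |

| run | time / h | substrate / % | target / % |
|---|---|---|---|
| red | 2.50 | 57.6 | 0.8 |
| red | 8.00 | 30.0 | 0.1 |
| red | 15.0 | 21.7 | 0 |
| red | 20.0 | 16.4 | 1.1 |
| red | 30.0 | 11.1 | 0.9 |
| red | 40.0 | 7.1 | 0 |
| red | 50.0 | 3.9 | 2.0 |
| violet | 6.00 | 33.8 | 0 |
| violet | 15.0 | 18.2 | 0 |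
| violet | 20.0 | 15.9 | 0 |
| violet | 30.0 | 12.7 | 0 |
| violet | 40.0 | 7.6 | 1.5 |
| violet | 50.0 | 5.5 | 0.6 |

(standard deviation of a reading: 1 percentage point)

- the analysis behind the earlier runs scatters by 1 percentage point, standard deviation
- the reaction counts as stopped when no species that holds the substrate changes by six tenths of a point or more over the second half of the time

* the state of affairs at 2.5 d: stopped, and by what, or still going (all of the substrate has reacted / forward and back rates have come level / it is still moving / the coupling partner has run out first)
* part of the substrate gone at 2.5 d
* the target standing at 2.5 d, as a percentage of the substrate charged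
* the intermediate A standing at 2.5 d, as a percentage of the substrate charged

Count turnovers of that tail, read as a first-order decay. Averaging red and violet, [substrate] goes from 16.1% at 20.0 h to 4.70% at 50.0 h. That gives a late half-life, the time in which the tail halves, of 16.8 h. Red and violet end at 3.9% and 5.5% on different partner charges, a gap of 1.6 percentage points with a scatter of 1 point, so these two runs show no gain on the substrate from the added partner.

From 50.0 h to 2.5 d is 0.594 of a late half-life, fewer than one turnover. Your count gives 3.11% substrate left, after 11.9% at 30.0 h, a drop of 8.8 points. So plan to leave the flask running past 2.5 d. Your count says nothing about intermediate A, which neither run read.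

The forecast says it is still moving, with 97% gone, 2% target and 95% intermediate A, holding that “the missing material must be standing as intermediate A”.

The flask gives it is still moving, with 95.9% gone, 2.99% target and 57.7% intermediate A.

    coupling partner ⇌ dormant form (K = 0.397, k = 0.00196 min⁻¹)
    intermediate A → intermediate B (k = 1.74 × 10⁻⁴ min⁻¹)
    substrate ⇌ intermediate A (K = 40.0, k = 0.00164 min⁻¹)
    intermediate C ⇌ intermediate E (K = 1.20, k = 0.0128 min⁻¹)
    intermediate D → target (k = 2.88 × 10⁻⁴ min⁻¹)
    substrate ⇌ intermediate C (K = 0.436, k = 0.00292 min⁻¹)
    coupling partner + intermediate B ⇌ intermediate D (K = 131 M⁻¹, k = 0.00999 M⁻¹ min⁻¹)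

This flask has not come to rest: substrate stands at 4.14% against your 3.11%, and the largest change between 1.25 d and 2.5 d is 11 points. Ten times the time still moves target to 81.4% and intermediate A to 0.320%. Substrate reaches 0.0100%, which is 8.69 halvings where your count allows 32.1, so at long times the count runs ahead of this flask.

For the same charge read at 15 h, counting back 0.297 of a late half-life from 20.0 h gives 19.8% substrate. That flask holds 19.7%.

The numbers in the tables were generated by integration for an exercise, noise included.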